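**Retrosynthetic overview**
- Target (all-cis) ⇐ hexabenzyl 3-aroyl-1,2-diaryl-1H-indene: one H2/Pd operation adds H2 syn to the C1=C2 enone from the face opposite the C3 aryl and removes all benzyl groups.
- Aroylindene ⇐ indenyl triflate + aryl stannane + CO (carbonylative Stille) ⇐ 2,3-diarylindan-1-one.
- Key disconnection, C2–C3 of the indanone: an alpha-aryl-alpha-diazo ketone gives a rhodium carbenoid whose ketone alpha-carbon acts as an electrophile (enolonium equivalent) and inserts into a diarylmethane C–H bond, setting C3.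
- Diazo ketone ⇐ benzyl ketone ⇐ Ivanov–Claisen condensation of an arylacetic acid with a 2-benzylated 3,5-dialkoxybenzoate (Friedel–Crafts).
- Ring order: all four benzene rings are bought; the cyclopentane ring is the only ring built (step 4).

**Assumptions**
- The target SMILES is read as (1R,2R,3R), i.e. the aroyl group at C1, the 3,5-dihydroxyphenyl at C2 and the 4-hydroxyphenyl at C3 all on the same face of the indane; the route is built for this all-cis isomer.
- Rh2(S-PTTL)4 (dirhodium tetrakis[N-phthaloyl-(S)-tert-leucinate]) is written for step 4; its sense of induction on this substrate is not known, and the mirror-image catalyst is used if the first run favours (3S).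
- Benzyl-protected building blocks 1, 2, 4 and 10 are taken as catalogue compounds.

**Route**

Step 1
Reactants: 1 methyl 3,5-bis(benzyloxy)benzoate; 2 [4-(benzyloxy)phenyl]methanol
Product: 3 methyl 3,5-bis(benzyloxy)-2-[4-(benzyloxy)benzyl]benzoate
Conditions: Bi(OTf)3 (5 mol %), MeNO2, 40 °C, 1 in excess (2.5 equiv), slow addition of 2
Reagents that add atoms: none
Why: Friedel–Crafts benzylation in which the 4-(benzyloxy)benzyl cation attacks C2 of 1 (para to one benzyloxy group, ortho to the other, the site at which 3,5-dialkoxybenzoates are also brominated and formylated), with excess 1 and the deactivating ester suppressing a second alkylation; no stereocenter.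

Step 2
Reactants: 3 methyl 3,5-bis(benzyloxy)-2-[4-(benzyloxy)benzyl]benzoate; 4 [3,5-bis(benzyloxy)phenyl]acetic acid
Product: 6 2-[3,5-bis(benzyloxy)phenyl]-1-{3,5-bis(benzyloxy)-2-[4-(benzyloxy)benzyl]phenyl}ethan-1-one, via beta-keto acid 5 (not isolated)
Conditions: 4, t-BuMgCl (2.2 equiv per 4), THF, 0 to 65 °C; then 3, 65 °C; aq HCl, rt
Reagents that add atoms: none
Why: Ivanov–Claisen condensation in which the magnesium enediolate of 4 is C-acylated by ester 3 and the beta-keto acid loses CO2 on acidification to give the benzyl ketone; no stereocenter.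

Step 3
Reactants: 6 2-[3,5-bis(benzyloxy)phenyl]-1-{3,5-bis(benzyloxy)-2-[4-(benzyloxy)benzyl]phenyl}ethan-1-one
Product: 7 2-[3,5-bis(benzyloxy)phenyl]-1-{3,5-bis(benzyloxy)-2-[4-(benzyloxy)benzyl]phenyl}-2-diazoethan-1-one
Conditions: p-ABSA, DBU, MeCN, 0 °C to rt
Reagents that add atoms: 4-acetamidobenzenesulfonyl azide (p-ABSA), CC(=O)Nc1ccc(cc1)S(=O)(=O)N=[N+]=[N-]
Why: Regitz diazo transfer to the methylene activated by both carbonyl and aryl, while the far less acidic diarylmethane CH2 is untouched; no stereocenter.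

Step 4
Reactants: 7 2-[3,5-bis(benzyloxy)phenyl]-1-{3,5-bis(benzyloxy)-2-[4-(benzyloxy)benzyl]phenyl}-2-diazoethan-1-one
Product: 8 (2R,3R)-4,6-bis(benzyloxy)-2-[3,5-bis(benzyloxy)phenyl]-3-[4-(benzyloxy)phenyl]-2,3-dihydro-1H-inden-1-one
Conditions: Rh2(S-PTTL)4 (1 mol %), CH2Cl2, 4 Å MS, −40 to 0 °C, slow addition of 7; then Et3N (0.2 equiv), rt
Reagents that add atoms: none
Why: Proposed new method: the rhodium carbenoid from 7 makes the carbon alpha to the ketone an electrophile (enolonium equivalent), which inserts 1,5 into one of the two enantiotopic, strongly hydridic C–H bonds of the doubly benzylic CH2 inside the chiral carboxylate pocket, closing the cyclopentanone and setting C3 as R (C2 is equilibrated to trans by Et3N and is erased in step 5); the closest known chemistry is the enantioselective intramolecular C–H insertion of alpha-aryl-alpha-diazo ketones to alpha-aryl cyclopentanones and of aryldiazoacetates into benzylic C–H bonds with phthalimido-carboxylate catalysts of divalent rhodium.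

Step 5
Reactants: 8 (2R,3R)-4,6-bis(benzyloxy)-2-[3,5-bis(benzyloxy)phenyl]-3-[4-(benzyloxy)phenyl]-2,3-dihydro-1H-inden-1-one
Product: 9 (1R)-5,7-bis(benzyloxy)-2-[3,5-bis(benzyloxy)phenyl]-1-[4-(benzyloxy)phenyl]-1H-inden-3-yl trifluoromethanesulfonate
Conditions: Tf2O, 2,6-di-tert-butyl-4-methylpyridine, CH2Cl2, −20 to 0 °C
Reagents that add atoms: trifluoromethanesulfonic anhydride (Tf2O), O=S(=O)(OS(=O)(=O)C(F)(F)F)C(F)(F)F
Why: Enol triflate formation by O-triflation and loss of the only alpha-hydrogen (C2–H) under non-basic conditions, so the aryl-bearing center (now C1 of the indene) keeps its configuration while C2 becomes sp2.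

Step 6
Reactants: 10 1-(benzyloxy)-4-bromobenzene
Product: 12 tributyl[4-(benzyloxy)phenyl]stannane, via aryllithium 11 (not isolated)
Conditions: n-BuLi, THF, −78 °C; then Bu3SnCl, −78 °C to rt
Reagents that add atoms: tributyltin chloride (Bu3SnCl), CCCC[Sn](Cl)(CCCC)CCCC
Why: Lithium–bromine exchange (faster at −78 °C than any attack on the benzyl ether) followed by substitution at tin; no stereocenter.

Step 7
Reactants: 9 (1R)-5,7-bis(benzyloxy)-2-[3,5-bis(benzyloxy)phenyl]-1-[4-(benzyloxy)phenyl]-1H-inden-3-yl trifluoromethanesulfonate; 12 tributyl[4-(benzyloxy)phenyl]stannane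
Product: 13 {(1S)-5,7-bis(benzyloxy)-2-[3,5-bis(benzyloxy)phenyl]-1-[4-(benzyloxy)phenyl]-1H-inden-3-yl}[4-(benzyloxy)phenyl]methanone
Conditions: CO (3 atm), Pd(PPh3)4 (5 mol %), LiCl (3 equiv), THF, 60 °C
Reagents that add atoms: carbon monoxide, [C-]#[O+]
Why: Carbonylative Stille coupling (oxidative addition of zerovalent palladium to the vinyl triflate, CO insertion, aryl transfer from tin) under neutral conditions, chosen because the indene C1–H of 13 is acidic and would racemize with the bases of a carbonylative Suzuki coupling; no new stereocenter (the descriptor changes from R to S only through CIP priorities).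

Step 8
Reactants: 13 {(1S)-5,7-bis(benzyloxy)-2-[3,5-bis(benzyloxy)phenyl]-1-[4-(benzyloxy)phenyl]-1H-inden-3-yl}[4-(benzyloxy)phenyl]methanone
Product: 15 [(1R,2R,3R)-2-(3,5-dihydroxyphenyl)-4,6-dihydroxy-3-(4-hydroxyphenyl)-2,3-dihydro-1H-inden-1-yl](4-hydroxyphenyl)methanone, via hexaphenol indene 14 (not isolated)
Conditions: H2 (4 atm), Pd(OH)2/C, EtOAc/MeOH (1:1), rt
Reagents that add atoms: none
Why: Heterogeneous hydrogenation with hydrogenolysis, in which both hydrogens add syn to the tetrasubstituted C=C from the face opposite the aryl group on the existing stereocenter, so the aroyl, 3,5-dihydroxyphenyl and 4-hydroxyphenyl groups end up on one face (C1 R and C2 R set here, all-cis to C3 R), while the six benzyl ethers are cleaved under neutral conditions that do not enolize the new alpha-keto center.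

**Compound list**
1 | methyl 3,5-bis(benzyloxy)benzoate | COC(=O)c1cc(OCc2ccccc2)cc(OCc2ccccc2)c1 | starting material
2 | [4-(benzyloxy)phenyl]methanol | OCc1ccc(OCc2ccccc2)cc1 | starting material
3 | methyl 3,5-bis(benzyloxy)-2-[4-(benzyloxy)benzyl]benzoate | COC(=O)c1cc(OCc2ccccc2)cc(OCc2ccccc2)c1Cc1ccc(OCc2ccccc2)cc1 | intermediate
4 | [3,5-bis(benzyloxy)phenyl]acetic acid | OC(=O)Cc1cc(OCc2ccccc2)cc(OCc2ccccc2)c1 | starting material
5 | racemic 2-[3,5-bis(benzyloxy)phenyl]-3-{3,5-bis(benzyloxy)-2-[4-(benzyloxy)benzyl]phenyl}-3-oxopropanoic acid (formed as its magnesium salt, not isolated) | OC(=O)C(c1cc(OCc2ccccc2)cc(OCc2ccccc2)c1)C(=O)c1cc(OCc2ccccc2)cc(OCc2ccccc2)c1Cc1ccc(OCc2ccccc2)cc1 | intermediate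
6 | 2-[3,5-bis(benzyloxy)phenyl]-1-{3,5-bis(benzyloxy)-2-[4-(benzyloxy)benzyl]phenyl}ethan-1-one | O=C(Cc1cc(OCc2ccccc2)cc(OCc2ccccc2)c1)c1cc(OCc2ccccc2)cc(OCc2ccccc2)c1Cc1ccc(OCc2ccccc2)cc1 | intermediate
7 | 2-[3,5-bis(benzyloxy)phenyl]-1-{3,5-bis(benzyloxy)-2-[4-(benzyloxy)benzyl]phenyl}-2-diazoethan-1-one | [N-]=[N+]=C(c1cc(OCc2ccccc2)cc(OCc2ccccc2)c1)C(=O)c1cc(OCc2ccccc2)cc(OCc2ccccc2)c1Cc1ccc(OCc2ccccc2)cc1 | intermediate
8 | (2R,3R)-4,6-bis(benzyloxy)-2-[3,5-bis(benzyloxy)phenyl]-3-[4-(benzyloxy)phenyl]-2,3-dihydro-1H-inden-1-one | O=C1[C@@H](c2cc(OCc3ccccc3)cc(OCc3ccccc3)c2)[C@H](c2ccc(OCc3ccccc3)cc2)c2c(OCc3ccccc3)cc(OCc3ccccc3)cc21 | intermediate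
9 | (1R)-5,7-bis(benzyloxy)-2-[3,5-bis(benzyloxy)phenyl]-1-[4-(benzyloxy)phenyl]-1H-inden-3-yl trifluoromethanesulfonate | FC(F)(F)S(=O)(=O)OC1=C(c2cc(OCc3ccccc3)cc(OCc3ccccc3)c2)[C@H](c2ccc(OCc3ccccc3)cc2)c2c(OCc3ccccc3)cc(OCc3ccccc3)cc21 | intermediate
10 | 1-(benzyloxy)-4-bromobenzene | Brc1ccc(OCc2ccccc2)cc1 | starting material
11 | [4-(benzyloxy)phenyl]lithium (not isolated) | [Li]c1ccc(OCc2ccccc2)cc1 | intermediate
12 | tributyl[4-(benzyloxy)phenyl]stannane | CCCC[Sn](CCCC)(CCCC)c1ccc(OCc2ccccc2)cc1 | intermediate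
13 | {(1S)-5,7-bis(benzyloxy)-2-[3,5-bis(benzyloxy)phenyl]-1-[4-(benzyloxy)phenyl]-1H-inden-3-yl}[4-(benzyloxy)phenyl]methanone | O=C(c1ccc(OCc2ccccc2)cc1)C1=C(c2cc(OCc3ccccc3)cc(OCc3ccccc3)c2)[C@H](c2ccc(OCc3ccccc3)cc2)c2c(OCc3ccccc3)cc(OCc3ccccc3)cc21 | intermediate
14 | [(1S)-2-(3,5-dihydroxyphenyl)-5,7-dihydroxy-1-(4-hydroxyphenyl)-1H-inden-3-yl](4-hydroxyphenyl)methanone (not isolated) | O=C(c1ccc(O)cc1)C1=C(c2cc(O)cc(O)c2)[C@H](c2ccc(O)cc2)c2c(O)cc(O)cc21 | intermediate
15 | [(1R,2R,3R)-2-(3,5-dihydroxyphenyl)-4,6-dihydroxy-3-(4-hydroxyphenyl)-2,3-dihydro-1H-inden-1-yl](4-hydroxyphenyl)methanone | O=C(c1ccc(O)cc1)[C@H]1c2cc(O)cc(O)c2[C@@H](c2ccc(O)cc2)[C@H]1c1cc(O)cc(O)c1 | target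

**Step count**
Total steps: 8. Longest linear sequence: 7 (steps 1, 2, 3, 4, 5, 7, 8); step 6 is a one-step side branch.

**Three steps most likely to fail, with fallbacks**

Step 4 (carbenoid C–H insertion). The risks are attack of the carbenoid on the 4-(benzyloxy)phenyl ring (ipso or Buchner pathways) and low enantioselectivity if the very hydridic C–H reacts through a stepwise hydride-transfer pathway. The fallback sets out from ketone 6 and moves the enantio-determining event to a reduction. DDQ (2.2 equiv, CH2Cl2, rt) abstracts hydride from the diarylmethane carbon, and the resulting cation is captured on carbon by the ketone enol (O-capture is reversible under these conditions). This gives racemic 4,6-bis(benzyloxy)-2-[3,5-bis(benzyloxy)phenyl]-3-[4-(benzyloxy)phenyl]-2,3-dihydro-1H-inden-1-one F1 (not isolated). The second equivalent of DDQ dehydrogenates it to 4,6-bis(benzyloxy)-2-[3,5-bis(benzyloxy)phenyl]-3-[4-(benzyloxy)phenyl]-1H-inden-1-one F2. Enantioselective conjugate reduction of this achiral indenone with a copper hydride catalyst (Cu(OAc)2, (R)-DTBM-SEGPHOS or its enantiomer as required, (EtO)2MeSiH, t-BuOH, toluene), followed by the same Et3N equilibration of C2, comes back to the route at 8.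

Step 7 (carbonylative Stille). The risks are slow aryl transfer to a hindered acylpalladium, direct non-carbonylative coupling, and erosion of the acidic indene stereocenter. The fallback sets out from triflate 9 and reverses the roles of the partners. Pd(PPh3)4, LiCl and Me3SnSnMe3 in dioxane at 60 °C give {(1R)-5,7-bis(benzyloxy)-2-[3,5-bis(benzyloxy)phenyl]-1-[4-(benzyloxy)phenyl]-1H-inden-3-yl}trimethylstannane F3. Base-free Stille acylation of this stannane with commercial 4-(benzyloxy)benzoyl chloride (PdCl2(PPh3)2, toluene, 60 °C) comes back to the route at 13.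

Step 8 (hydrogenation with hydrogenolysis). The risks are over-reduction of the aryl ketone, palladium-mediated double-bond migration that could erode the ee, and incomplete reduction of the tetrasubstituted alkene once the phenols are free. The fallback sets out from 13 and separates the two events. Homogeneous hydrogenation with [Ir(cod)(PCy3)(py)]PF6 (H2 1 atm, CH2Cl2, rt), which reduces tetrasubstituted alkenes and leaves benzyl ethers and the ketone intact, gives {(1R,2R,3R)-4,6-bis(benzyloxy)-2-[3,5-bis(benzyloxy)phenyl]-3-[4-(benzyloxy)phenyl]-2,3-dihydro-1H-inden-1-yl}[4-(benzyloxy)phenyl]methanone F4 by addition anti to the C3 aryl group. Neutral transfer hydrogenolysis (Pd/C, cyclohexa-1,4-diene, EtOH, rt) then removes the six benzyl groups and comes back to the route at 15.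

**Further compounds**
F1 | step 4 | racemic 4,6-bis(benzyloxy)-2-[3,5-bis(benzyloxy)phenyl]-3-[4-(benzyloxy)phenyl]-2,3-dihydro-1H-inden-1-one | O=C1C(c2cc(OCc3ccccc3)cc(OCc3ccccc3)c2)C(c2ccc(OCc3ccccc3)cc2)c2c(OCc3ccccc3)cc(OCc3ccccc3)cc21
F2 | step 4 | 4,6-bis(benzyloxy)-2-[3,5-bis(benzyloxy)phenyl]-3-[4-(benzyloxy)phenyl]-1H-inden-1-one | O=C1C(c2cc(OCc3ccccc3)cc(OCc3ccccc3)c2)=C(c2ccc(OCc3ccccc3)cc2)c2c(OCc3ccccc3)cc(OCc3ccccc3)cc21
F3 | step 7 | {(1R)-5,7-bis(benzyloxy)-2-[3,5-bis(benzyloxy)phenyl]-1-[4-(benzyloxy)phenyl]-1H-inden-3-yl}trimethylstannane | C[Sn](C)(C)C1=C(c2cc(OCc3ccccc3)cc(OCc3ccccc3)c2)[C@H](c2ccc(OCc3ccccc3)cc2)c2c(OCc3ccccc3)cc(OCc3ccccc3)cc21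
F4 | step 8 | {(1R,2R,3R)-4,6-bis(benzyloxy)-2-[3,5-bis(benzyloxy)phenyl]-3-[4-(benzyloxy)phenyl]-2,3-dihydro-1H-inden-1-yl}[4-(benzyloxy)phenyl]methanone | O=C(c1ccc(OCc2ccccc2)cc1)[C@H]1c2cc(OCc3ccccc3)cc(OCc3ccccc3)c2[C@@H](c2ccc(OCc3ccccc3)cc2)[C@H]1c1cc(OCc2ccccc2)cc(OCc2ccccc2)c1
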